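**Retrosynthetic overview**

1. Target 10 ⇐ diacetate 9 (hydrolysis of two acetates); 9 ⇐ anhydride 6 + bromide 8 by cutting the side-chain bond between the ketone carbon C2′ and the first chain methylene C3′.
2. Enabling feature: the carboxyl carbon on ring carbon C1, ring carbons C1 and C6, the benzylic C1′ and the ketone carbon C2′ form a 1,5-dicarbonyl (homophthalic) array. It closes to a six-membered cyclic anhydride (isochromane-1,3-dione ring: C1, O2, C3, C4, C4a, C8a), in which C2′ (= C3 of that ring) is an activated alkanoyl carbon and the benzoate is its own leaving group.
3. Key step: nickel-catalysed reductive ring-opening coupling of 6 at C3 with the primary bromide 8. One operation makes the C2′–C3′ bond, the ketone and the free benzoic acid from two bench-stable electrophiles, with no organometallic reagent and no protection of the acid.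
4. 6 ⇐ 2,4-dimethoxy-6-methylbenzoic acid 1: lateral lithiation/carboxylation (C1′–C2′ bond), chelation-controlled cleavage of the ortho methyl ether, then Ac2O (anhydride closure and phenol acetate together).
5. Ring order: the benzene ring is bought with 1; the only ring made is the temporary anhydride ring (step 3), which the key step opens again.

Key step: step 5

Remark: the target is achiral, so no stereocentre has to be set; ring carbons are numbered C1 (carboxyl-bearing) to C6 and side-chain carbons C1′ (benzylic CH2) to C13′ (CH2OH).

**Route**

Step 1
Reactants: 1 2,4-dimethoxy-6-methylbenzoic acid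
Product: 3 2-(carboxymethyl)-4,6-dimethoxybenzoic acid, via dilithium benzylic dianion 2 (not isolated)
Conditions: LiN(iPr)2 (2.3 equiv), THF, −78 → 0 °C; CO2 (gas), −78 °C → rt; then 2 M HCl
Reagents that add atoms: carbon dioxide, O=C=O
Why: Lateral (benzylic) lithiation of an o-toluic acid, in which the lithium carboxylate directs the amide base to the ortho methyl group, followed by carboxylation of the dianion, is the established way from o-toluic acids to homophthalic acids.

Step 2
Reactants: 3 2-(carboxymethyl)-4,6-dimethoxybenzoic acid
Product: 4 2-(carboxymethyl)-6-hydroxy-4-methoxybenzoic acid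
Conditions: BCl3 (1 M in CH2Cl2, 3.5 equiv), CH2Cl2, −78 → 0 °C; then H2O/THF, rt
Reagents that add atoms: none
Why: Chelation-controlled Lewis-acid ether cleavage: boron bound to the benzoic carboxyl forms a six-membered chelate only with the ortho 6-methoxy group, so chloride removes that methyl group while the para 4-methoxy group, which cannot chelate, should stay.

Step 3
Reactants: 4 2-(carboxymethyl)-6-hydroxy-4-methoxybenzoic acid
Product: 6 8-acetoxy-6-methoxyisochromane-1,3-dione, via 8-hydroxy-6-methoxyisochromane-1,3-dione 5 (not isolated)
Conditions: Ac2O (neat, excess), 120 °C; evaporation, crystallisation from toluene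
Reagents that add atoms: acetic anhydride, CC(=O)OC(C)=O
Why: Dehydrative cyclisation of a homophthalic acid to its six-membered anhydride through the mixed anhydride (6-exo-trig acyl substitution) is standard, and the same reagent acetylates the phenol; no base is present that could C-acetylate the acidic C4.

Step 4
Reactants: 7 11-bromoundecan-1-ol
Product: 8 11-bromoundecyl acetate
Conditions: Ac2O (1.5 equiv), pyridine, 0 °C → rt
Reagents that add atoms: acetic anhydride, CC(=O)OC(C)=O
Why: Routine O-acetylation (nucleophilic acyl substitution) masks the primary alcohol, which would otherwise open the anhydride in step 5, as an ester that is inert to nickel and zinc and is removed in step 6.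

Step 5
Reactants: 6 8-acetoxy-6-methoxyisochromane-1,3-dione; 8 11-bromoundecyl acetate (1.5 equiv)
Product: 9 2-(acetyloxy)-6-[13-(acetyloxy)-2-oxotridecyl]-4-methoxybenzoic acid
Conditions: NiBr2(MeOCH2CH2OMe) (10 mol %), 4,4′-di-tert-butyl-2,2′-bipyridine (12 mol %), Zn powder (2.5 equiv), NaI (25 mol %), DMA, 0 → 23 °C; then cold 1 M HCl
Reagents that add atoms: none
Why: Proposed new method: zerovalent nickel (from the nickel dibromide complex, the bipyridine and Zn) should insert into the C3(acyl)–O2 bond of the anhydride ring of 6 to give an acylnickel arenecarboxylate, which captures the primary alkyl radical formed from 8 by halogen abstraction at monovalent nickel; reductive elimination from the trivalent acyl(alkyl)nickel forms the C2′–C3′ bond and releases 9 as its zinc benzoate. The closest known reaction type is the nickel-catalysed reductive (cross-electrophile) ring-opening alkylation of saturated cyclic anhydrides such as succinic and glutaric anhydrides with alkyl bromides, together with the nickel-catalysed alkylation of the same anhydrides by organozinc reagents; new here is a benzo-fused, unsymmetrical anhydride with an acidic C4 methylene. No ring is closed (the anhydride ring is opened) and no stereocentre is formed. The step needs site selectivity between the two acyl C–O bonds: C1 is an aroyl carbonyl flanked by the 8-acetoxy group and the ring fusion and deactivated by the para 6-methoxy donor, whereas C3 is an unhindered alkanoyl carbonyl, the position at which alcohols and amines are known to open this ring system. It also needs coupling to outrun loss of CO from the arylacetylnickel, which the bipyridine ligand, the low temperature and fast radical capture should secure, and the base-free medium without any organometallic reagent should leave the acidic C4–H and both acetates untouched.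

Step 6
Reactants: 9 2-(acetyloxy)-6-[13-(acetyloxy)-2-oxotridecyl]-4-methoxybenzoic acid
Product: 10 2-hydroxy-6-(13-hydroxy-2-oxotridecyl)-4-methoxybenzoic acid
Conditions: LiOH (6 equiv), THF/H2O 3:1, 0 °C → rt; then 1 M HCl to pH 3 at 0 °C, extraction without heating
Reagents that add atoms: none
Why: Saponification (acyl–oxygen cleavage) removes the aryl and the primary alkyl acetate while the product is held as carboxylate and phenoxide, which cannot lactonise onto the ketone, and cold mild acidification should free the keto acid without closing it to the isocoumarin.

**Compound list**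

1 | 2,4-dimethoxy-6-methylbenzoic acid | Cc1cc(OC)cc(OC)c1C(=O)O | starting material
2 | dilithium benzylic dianion of 1 | [Li+].[Li+].[CH2-]c1cc(OC)cc(OC)c1C(=O)[O-] | intermediate
3 | 2-(carboxymethyl)-4,6-dimethoxybenzoic acid | OC(=O)Cc1cc(OC)cc(OC)c1C(=O)O | intermediate
4 | 2-(carboxymethyl)-6-hydroxy-4-methoxybenzoic acid | OC(=O)Cc1cc(OC)cc(O)c1C(=O)O | intermediate
5 | 8-hydroxy-6-methoxyisochromane-1,3-dione | O=C1Cc2cc(OC)cc(O)c2C(=O)O1 | intermediate
6 | 8-acetoxy-6-methoxyisochromane-1,3-dione | CC(=O)Oc1cc(OC)cc2CC(=O)OC(=O)c12 | intermediate
7 | 11-bromoundecan-1-ol | OCCCCCCCCCCCBr | starting material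
8 | 11-bromoundecyl acetate | CC(=O)OCCCCCCCCCCCBr | intermediate
9 | 2-(acetyloxy)-6-[13-(acetyloxy)-2-oxotridecyl]-4-methoxybenzoic acid | CC(=O)OCCCCCCCCCCCC(=O)Cc1cc(OC)cc(OC(C)=O)c1C(=O)O | intermediate
10 | 2-hydroxy-6-(13-hydroxy-2-oxotridecyl)-4-methoxybenzoic acid | COc1cc(O)c(C(=O)O)c(CC(=O)CCCCCCCCCCCO)c1 | target

**Step count and risks**

Total step count: 6. Longest linear sequence: 5 steps (steps 1, 2, 3, 5, 6).

Most at risk is step 5, the proposed nickel coupling. Nickel may insert into the aroyl C1–O2 bond instead of C3–O2, the arylacetylnickel may lose CO before it meets the alkyl radical, or the acidic C4–H may protonate alkylnickel species and drain the bromide by reduction. The fallback uses known chemistry, sets out from 6 and 8 and comes back at 9. Anhydride 6 would be opened at C3 by ethanethiol (iPr2NEt, CH2Cl2, −20 °C; thiols should attack the non-conjugated carbonyl as alcohols and amines do) to give the thioester acid 2-acetoxy-6-[2-(ethylsulfanyl)-2-oxoethyl]-4-methoxybenzoic acid F1. Bromide 8 would be converted by direct zinc insertion (Zn, cat. I2, DMA, 70 °C) into (11-acetoxyundecyl)zinc bromide F2. Fukuyama coupling of F1 (first masked as its sodium carboxylate with 1 equiv NaH) with F2 (PdCl2(PPh3)2, 5 mol %, THF/toluene, rt), then cold dilute HCl, would return to 9. The acyl donor is then regiodefined before the C–C bond is made, and the thioester–organozinc ketone synthesis tolerates acetates, acidic α-protons and carboxylates.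

Second is step 2. The diacid 3 dissolves poorly in CH2Cl2 and offers boron two carboxyl groups, so ether cleavage may stall or lose its chelation control and spread to the para methoxy group. The fallback sets out from 3 and comes back at 4. Both acids would be methylated (MeI, K2CO3, DMF) to the soluble diester methyl 2,4-dimethoxy-6-(2-methoxy-2-oxoethyl)benzoate F3, in which only the aryl ester carbonyl can chelate the ortho methoxy group. BCl3 (CH2Cl2, −78 → 0 °C) should then give the salicylate methyl 2-hydroxy-4-methoxy-6-(2-methoxy-2-oxoethyl)benzoate F4, and saponification of both esters (NaOH, aq. MeOH, reflux, then HCl) would deliver 4.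

Third is step 1. The amide base may deprotonate the ring C–H between the two methoxy groups instead of the methyl group, or the dianion may form incompletely and be quenched by proton transfer, so that carboxylation stays partial. The fallback sets out from 1 and comes back at 3. Acid 1 would be esterified (MeI, K2CO3, acetone) to methyl 2,4-dimethoxy-6-methylbenzoate F5, whose methyl group is acidified by the conjugated ester and needs only a monoanion. Lateral lithiation (LiN(iPr)2, THF, −78 °C) and CO2 would give the half ester 2-[3,5-dimethoxy-2-(methoxycarbonyl)phenyl]acetic acid F6, and hydrolysis of the hindered aryl ester (KOH, aq. EtOH, reflux, then HCl) would give 3.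

**Further compounds**

F1 | step 5 | 2-acetoxy-6-[2-(ethylsulfanyl)-2-oxoethyl]-4-methoxybenzoic acid | CCSC(=O)Cc1cc(OC)cc(OC(C)=O)c1C(=O)O
F2 | step 5 | (11-acetoxyundecyl)zinc bromide | CC(=O)OCCCCCCCCCCC[Zn]Br
F3 | step 2 | methyl 2,4-dimethoxy-6-(2-methoxy-2-oxoethyl)benzoate | COC(=O)Cc1cc(OC)cc(OC)c1C(=O)OC
F4 | step 2 | methyl 2-hydroxy-4-methoxy-6-(2-methoxy-2-oxoethyl)benzoate | COC(=O)Cc1cc(OC)cc(O)c1C(=O)OC
F5 | step 1 | methyl 2,4-dimethoxy-6-methylbenzoate | Cc1cc(OC)cc(OC)c1C(=O)OC
F6 | step 1 | 2-[3,5-dimethoxy-2-(methoxycarbonyl)phenyl]acetic acid | OC(=O)Cc1cc(OC)cc(OC)c1C(=O)OC
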